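**Plan**
1. Retrosynthetic cuts: first the C5–vinyl bond of the acrylic acid (Mizoroki–Heck), then O1–C2 and C2–C3 of the dihydrofuran ring together in one [4+1] event, then the benzylic C–S bond of a sulfone and the C3–CH2O bond (hydroxymethylation of a salicylaldehyde).
2. Enabling feature: O1, C7a, C3a and C3 make up a four-atom o-quinone methide (ring oxygen, two carbons of the benzo ring, one exocyclic carbon); C2 with its 3,4-dimethoxyphenyl group is the single carbon that links C3 to O1 and completes the five-membered ring.
3. Forward order: 5-bromo-2,3-dihydroxybenzaldehyde receives a MOM group on O3 and a hydroxymethyl carbon, is silylated and turned into a 2-(1-tosylalkyl)phenol; a benzylsulfonium salt is made separately from isothiocineole; carbonate joins the two and closes the dihydrofuran ring, the only ring formed; Heck coupling with acrylic acid and acid hydrolysis finish.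
4. Stereochemistry: C2 (R) comes from the chiral sulfide carried by the ylide and C3 (S) from the trans-selective annulation in the same step; the E alkene comes from the Heck reaction; the carbinol and sulfone centres before the key step are racemic and vanish in the quinone methide.

Key step: step 6

Assumption: the sulfide is benzylated on its exo lone pair and its ylide reacts on the face turned away from the gem-dimethyl carbon, as in its epoxidations; on this model the (1S,4S,5S) sulfide leads to 2R, and if the sense proved opposite the (1R,4R,5R) sulfide would be used with no other change.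

**Route**

Step 1
Reactants: 1 5-bromo-2,3-dihydroxybenzaldehyde
Product: 2 5-bromo-2-hydroxy-3-(methoxymethoxy)benzaldehyde
Conditions: NaH (2.2 equiv), DMF, 0 °C; MOMCl (1.0 equiv), 0 °C to rt
Reagents that add atoms: chloromethyl methyl ether, COCCl
Why: In the dianion the O3 phenoxide, which is neither conjugated with nor chelated to the formyl group, is the more nucleophilic oxygen, so Williamson-type alkylation with one equivalent of MOMCl should go to O3 only, as in the known selective 3-O-benzylation of 2,3-dihydroxybenzaldehyde.

Step 2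
Reactants: 2 5-bromo-2-hydroxy-3-(methoxymethoxy)benzaldehyde
Product: 4 1-[5-bromo-2-hydroxy-3-(methoxymethoxy)phenyl]ethane-1,2-diol (racemic), via beta-hydroxy silane 3 (not isolated)
Conditions: (isopropoxydimethylsilyl)methylmagnesium chloride (2.5 equiv, from the chlorosilane and Mg), THF, 0 °C; aq NH4Cl; then KF, KHCO3, 30% H2O2, THF/MeOH, rt
Reagents that add atoms: (isopropoxydimethylsilyl)methylmagnesium chloride, CC(C)O[Si](C)(C)C[Mg]Cl; hydrogen peroxide, OO
Why: Grignard addition of the silylmethyl reagent to the aldehyde (one equivalent is spent on the phenol) and Tamao–Fleming oxidation of the C–Si bond should give the 1,2-diol, the acid-free work-up being chosen to avoid Peterson elimination; the new carbinol centre is racemic and is erased in step 6.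

Step 3
Reactants: 4 1-[5-bromo-2-hydroxy-3-(methoxymethoxy)phenyl]ethane-1,2-diol
Product: 6 4-bromo-2-[2-(tert-butyldimethylsilyloxy)-1-hydroxyethyl]-6-(methoxymethoxy)phenol (racemic), via bis-silyl ether 5 (not isolated)
Conditions: TBSCl (2.2 equiv), imidazole, DMF, 0 °C; then KHF2, MeOH, rt
Reagents that add atoms: tert-butyldimethylsilyl chloride, CC(C)(C)[Si](C)(C)Cl
Why: Silylation should take the phenol and the primary alcohol ahead of the hindered benzylic alcohol, and KHF2 in methanol then cleaves only the aryl silyl ether (phenoxide is the better leaving group on silicon) without basic conditions that could move silicon to the benzylic oxygen; this is a standard protection and selective desilylation pair.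

Step 4
Reactants: 6 4-bromo-2-[2-(tert-butyldimethylsilyloxy)-1-hydroxyethyl]-6-(methoxymethoxy)phenol; 7 sodium p-toluenesulfinate
Product: 8 4-bromo-2-[2-(tert-butyldimethylsilyloxy)-1-(p-tolylsulfonyl)ethyl]-6-(methoxymethoxy)phenol (racemic)
Conditions: 7 (3 equiv), CF3CO2H (2 equiv), CH2Cl2, 0 °C to rt
Reagents that add atoms: none
Why: Acid-promoted ionisation of the o-hydroxybenzyl alcohol to the protonated o-quinone methide and capture at sulfur by p-toluenesulfinic acid (SN1-type substitution, the usual way to 2-(1-sulfonylalkyl)phenols) should give the sulfone, and because less CF3CO2H than sulfinate is used the medium is never more acidic than the sulfinic acid, which spares the MOM and silyl ethers.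

Step 5
Reactants: 9 (1S,4S,5S)-isothiocineole; 10 3,4-dimethoxybenzyl bromide
Product: 11 (1S,4S,5S,6S)-6-(3,4-dimethoxybenzyl)-4,7,7-trimethyl-6-thiabicyclo[3.2.1]octan-6-ium trifluoromethanesulfonate
Conditions: 10 (1.5 equiv), LiOSO2CF3 (5 equiv), CH2Cl2/H2O, rt
Reagents that add atoms: lithium trifluoromethanesulfonate, [Li+].[O-]S(=O)(=O)C(F)(F)F
Why: SN2 S-alkylation of the sulfide by the benzylic bromide on the less hindered exo lone pair should give a single sulfonium diastereomer, and exchange of bromide for the non-nucleophilic triflate in the two-phase mixture stops the reverse reaction.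

Step 6
Reactants: 8 4-bromo-2-[2-(tert-butyldimethylsilyloxy)-1-(p-tolylsulfonyl)ethyl]-6-(methoxymethoxy)phenol; 11 (1S,4S,5S,6S)-6-(3,4-dimethoxybenzyl)-4,7,7-trimethyl-6-thiabicyclo[3.2.1]octan-6-ium trifluoromethanesulfonate
Product: 15 (2R,3S)-5-bromo-3-(tert-butyldimethylsilyloxymethyl)-2-(3,4-dimethoxyphenyl)-7-(methoxymethoxy)-2,3-dihydrobenzofuran, via quinone methide 12 (not isolated), via sulfonium ylide 13 (not isolated), via phenoxide betaine 14 (not isolated)
Conditions: 11 (1.3 equiv), Cs2CO3 (3 equiv), CH2Cl2, −20 °C to rt
Reagents that add atoms: none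
Why: Proposed new method: Cs2CO3 should do two jobs, expelling p-toluenesulfinate from the phenoxide of 8 to give the E-configured o-quinone methide 12 and deprotonating 11 to the benzylic sulfonium ylide 13, whose carbon adds to the exocyclic methide carbon (C2–C3 bond) with rearomatisation to the phenoxide betaine 14, after which the phenoxide displaces the sulfide with inversion (O1–C2 bond) in a 5-exo-tet closure of the dihydrofuran ring. The closest known reactions are the carbonate-mediated [4+1] annulation of 2-(1-sulfonylalkyl)phenols with achiral sulfonium ylides to trans-2,3-dihydrobenzofurans and the epoxidations and aziridinations of benzylic isothiocineole ylides; what has not been shown is absolute control of this annulation by a chiral sulfide, here with an alkyl-type methide substituent. C2 is controlled by the sulfide: a single sulfonium diastereomer, an ylide conformer with the aryl group turned away from the bicycle and a face blocked by the gem-dimethyl carbon should fix the configuration of the ylide carbon in 14, and the invertive closure then gives 2R. C3 is controlled by the approach of the two partners through the transition state leading to the anti betaine, which places the silyloxymethyl arm and the aryl group trans across the new ring (3S). The step needs C-attack of the ylide to outrun tautomerisation of 12 to an enol ether and O-benzylation of the phenoxide by 11; slow release of 12 at low temperature into an excess of the strongly nucleophilic semistabilised ylide, the small silyloxymethyl substituent and the absence of any other acceptor (the aryl bromide and both acetals are inert) should secure this.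

Step 7
Reactants: 15 (2R,3S)-5-bromo-3-(tert-butyldimethylsilyloxymethyl)-2-(3,4-dimethoxyphenyl)-7-(methoxymethoxy)-2,3-dihydrobenzofuran; 16 acrylic acid
Product: 17 (E)-3-[(2R,3S)-3-(tert-butyldimethylsilyloxymethyl)-2-(3,4-dimethoxyphenyl)-7-(methoxymethoxy)-2,3-dihydrobenzofuran-5-yl]prop-2-enoic acid
Conditions: 16 (2 equiv), Pd(OAc)2 (5 mol %), P(o-tol)3 (10 mol %), Et3N (3 equiv), DMF, 100 °C
Reagents that add atoms: none
Why: Mizoroki–Heck reaction: zerovalent palladium formed in situ inserts into the C5–Br bond, syn carbopalladation of the acrylate and syn β-hydride elimination should give the E cinnamic acid, and the two stereocentres, the silyl ether and the acetal are untouched by the amine base.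

Step 8
Reactants: 17 (E)-3-[(2R,3S)-3-(tert-butyldimethylsilyloxymethyl)-2-(3,4-dimethoxyphenyl)-7-(methoxymethoxy)-2,3-dihydrobenzofuran-5-yl]prop-2-enoic acid
Product: 18 (E)-3-[(2R,3S)-2-(3,4-dimethoxyphenyl)-7-hydroxy-3-(hydroxymethyl)-2,3-dihydrobenzofuran-5-yl]prop-2-enoic acid
Conditions: 2 M HCl (aq), THF, 40 °C
Reagents that add atoms: none
Why: Aqueous acid should hydrolyse the aryl MOM acetal and the primary silyl ether in one operation (acetal hydrolysis and acid desilylation) without esterifying the acid in the alcohol-free medium, and C3 is not affected while any reversible opening of the benzylic C2–O1 bond would reclose to the more stable trans isomer.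

**Compound list**
1 | 5-bromo-2,3-dihydroxybenzaldehyde | O=Cc1cc(Br)cc(O)c1O | starting material
2 | 5-bromo-2-hydroxy-3-(methoxymethoxy)benzaldehyde | O=Cc1cc(Br)cc(OCOC)c1O | intermediate
3 | 4-bromo-2-[1-hydroxy-2-(isopropoxydimethylsilyl)ethyl]-6-(methoxymethoxy)phenol (racemic, formed in situ) | CC(C)O[Si](C)(C)CC(O)c1cc(Br)cc(OCOC)c1O | intermediate
4 | 1-[5-bromo-2-hydroxy-3-(methoxymethoxy)phenyl]ethane-1,2-diol (racemic) | OCC(O)c1cc(Br)cc(OCOC)c1O | intermediate
5 | 1-[5-bromo-2-(tert-butyldimethylsilyloxy)-3-(methoxymethoxy)phenyl]-2-(tert-butyldimethylsilyloxy)ethanol (racemic, formed in situ) | CC(C)(C)[Si](C)(C)OCC(O)c1cc(Br)cc(OCOC)c1O[Si](C)(C)C(C)(C)C | intermediate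
6 | 4-bromo-2-[2-(tert-butyldimethylsilyloxy)-1-hydroxyethyl]-6-(methoxymethoxy)phenol (racemic) | CC(C)(C)[Si](C)(C)OCC(O)c1cc(Br)cc(OCOC)c1O | intermediate
7 | sodium p-toluenesulfinate | Cc1ccc(cc1)S(=O)[O-].[Na+] | starting material
8 | 4-bromo-2-[2-(tert-butyldimethylsilyloxy)-1-(p-tolylsulfonyl)ethyl]-6-(methoxymethoxy)phenol (racemic) | Cc1ccc(cc1)S(=O)(=O)C(CO[Si](C)(C)C(C)(C)C)c1cc(Br)cc(OCOC)c1O | intermediate
9 | (1S,4S,5S)-4,7,7-trimethyl-6-thiabicyclo[3.2.1]octane (isothiocineole) | C[C@H]1CC[C@H]2C[C@@H]1SC2(C)C | starting material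
10 | 3,4-dimethoxybenzyl bromide | COc1ccc(CBr)cc1OC | starting material
11 | (1S,4S,5S,6S)-6-(3,4-dimethoxybenzyl)-4,7,7-trimethyl-6-thiabicyclo[3.2.1]octan-6-ium trifluoromethanesulfonate (benzyl group exo on sulfur) | COc1ccc(C[S@+]3[C@H]4C[C@H](CC[C@@H]4C)C3(C)C)cc1OC.[O-]S(=O)(=O)C(F)(F)F | intermediate
12 | (6E)-4-bromo-6-[2-(tert-butyldimethylsilyloxy)ethylidene]-2-(methoxymethoxy)cyclohexa-2,4-dien-1-one (o-quinone methide, formed in situ) | O=C1C(OCOC)=CC(Br)=C/C1=C\CO[Si](C)(C)C(C)(C)C | intermediate
13 | (3,4-dimethoxyphenyl)[(1S,4S,5S)-4,7,7-trimethyl-6-thiabicyclo[3.2.1]octan-6-ium-6-yl]methanide (sulfonium ylide of 11, formed in situ) | COc1ccc([CH-][S@+]3[C@H]4C[C@H](CC[C@@H]4C)C3(C)C)cc1OC | intermediate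
14 | 4-bromo-2-[(1S,2S)-3-(tert-butyldimethylsilyloxy)-1-(3,4-dimethoxyphenyl)-1-[(1S,4S,5S)-4,7,7-trimethyl-6-thiabicyclo[3.2.1]octan-6-ium-6-yl]propan-2-yl]-6-(methoxymethoxy)phenolate (zwitterion, sulfur configured as in 11, formed in situ) | COc1ccc([C@@H]([S@+]3[C@H]4C[C@H](CC[C@@H]4C)C3(C)C)[C@H](CO[Si](C)(C)C(C)(C)C)c2cc(Br)cc(OCOC)c2[O-])cc1OC | intermediate
15 | (2R,3S)-5-bromo-3-(tert-butyldimethylsilyloxymethyl)-2-(3,4-dimethoxyphenyl)-7-(methoxymethoxy)-2,3-dihydrobenzofuran (trans) | COc1ccc([C@@H]2Oc3c(OCOC)cc(Br)cc3[C@H]2CO[Si](C)(C)C(C)(C)C)cc1OC | intermediate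
16 | acrylic acid | C=CC(=O)O | starting material
17 | (E)-3-[(2R,3S)-3-(tert-butyldimethylsilyloxymethyl)-2-(3,4-dimethoxyphenyl)-7-(methoxymethoxy)-2,3-dihydrobenzofuran-5-yl]prop-2-enoic acid | COc1ccc([C@@H]2Oc3c(OCOC)cc(/C=C/C(=O)O)cc3[C@H]2CO[Si](C)(C)C(C)(C)C)cc1OC | intermediate
18 | (E)-3-[(2R,3S)-2-(3,4-dimethoxyphenyl)-7-hydroxy-3-(hydroxymethyl)-2,3-dihydrobenzofuran-5-yl]prop-2-enoic acid | COc1ccc([C@@H]2Oc3c(O)cc(/C=C/C(=O)O)cc3[C@H]2CO)cc1OC | target

Total step count: 8. Longest linear sequence: 7 steps (steps 1, 2, 3, 4, 6, 7, 8); step 5 is a one-step branch that joins at step 6.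

**Steps most likely to fail**

1. Step 6 (the proposed new method). The ylide may add through both of its faces or conformers when its partner is a quinone methide and not a carbonyl group, so that the sulfide transfers its chirality only in part. The fallback takes the stereochemical demand out of the annulation and uses known chemistry; it sets out from 8 and 10 and comes back at 15. Dimethyl sulfide and 10 in acetone give (3,4-dimethoxybenzyl)dimethylsulfonium bromide F1. With Cs2CO3 in CH2Cl2, 8 and F1 undergo the established racemic [4+1] annulation to racemic trans-5-bromo-3-(tert-butyldimethylsilyloxymethyl)-2-(3,4-dimethoxyphenyl)-7-(methoxymethoxy)-2,3-dihydrobenzofuran F2. The enantiomers of F2 are separated by preparative chromatography on a chiral stationary phase (amylose tris(3,5-dimethylphenylcarbamate)), and the (2R,3S) enantiomer is 15.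

2. Step 4. The acid may strip the MOM or silyl group before the benzylic alcohol ionises, since ionisation is slowed by the β-silyloxy group and the bromo substituent, or the cation may undergo a 1,2-hydride shift towards an arylacetaldehyde. The fallback avoids acid; it sets out from 6 and comes back at 8. Acetic anhydride, pyridine and DMAP convert 6 into 2-[1-acetoxy-2-(tert-butyldimethylsilyloxy)ethyl]-4-bromo-6-(methoxymethoxy)phenyl acetate F3. Stirring F3 with an excess of 7 and NaHCO3 in aqueous DMF hydrolyses the aryl acetate first; the phenoxide expels the benzylic acetate, sulfinate adds to the quinone methide, and acidification gives 8.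

3. Step 8. Hydrolysis of the aryl MOM ether may be slow enough that the benzylic C2–O1 bond, a p-alkoxybenzyl aryl ether, opens in the acid, with epimerisation at C2 or loss of the hydroxymethyl arm as formaldehyde. The fallback uses no Brønsted acid; it sets out from 17 and comes back at 18. Trimethylsilyl trifluoromethanesulfonate and 2,2′-bipyridyl in MeCN at 0 °C, then water, cleave only the aryl MOM ether and give (E)-3-[(2R,3S)-3-(tert-butyldimethylsilyloxymethyl)-2-(3,4-dimethoxyphenyl)-7-hydroxy-2,3-dihydrobenzofuran-5-yl]prop-2-enoic acid F4. Tetrabutylammonium fluoride in THF then removes the silyl group from F4 and gives 18.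

**Further compounds**
F1 | step 6 | (3,4-dimethoxybenzyl)dimethylsulfonium bromide | COc1ccc(C[S+](C)C)cc1OC.[Br-]
F2 | step 6 | racemic trans-5-bromo-3-(tert-butyldimethylsilyloxymethyl)-2-(3,4-dimethoxyphenyl)-7-(methoxymethoxy)-2,3-dihydrobenzofuran (both enantiomers) | COc1ccc([C@@H]2Oc3c(OCOC)cc(Br)cc3[C@H]2CO[Si](C)(C)C(C)(C)C)cc1OC.COc1ccc([C@H]2Oc3c(OCOC)cc(Br)cc3[C@@H]2CO[Si](C)(C)C(C)(C)C)cc1OC
F3 | step 4 | 2-[1-acetoxy-2-(tert-butyldimethylsilyloxy)ethyl]-4-bromo-6-(methoxymethoxy)phenyl acetate (racemic) | CC(=O)OC(CO[Si](C)(C)C(C)(C)C)c1cc(Br)cc(OCOC)c1OC(C)=O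
F4 | step 8 | (E)-3-[(2R,3S)-3-(tert-butyldimethylsilyloxymethyl)-2-(3,4-dimethoxyphenyl)-7-hydroxy-2,3-dihydrobenzofuran-5-yl]prop-2-enoic acid | COc1ccc([C@@H]2Oc3c(O)cc(/C=C/C(=O)O)cc3[C@H]2CO[Si](C)(C)C(C)(C)C)cc1OC
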